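**Plan**
- Cuts: first the eleven O-benzyl groups and one benzoate; then, in one stroke, the upper interflavan bond C4–C8 and the C2–C3 bond of the pyran ring (ring C) of the upper epiafzelechin unit; then the lower interflavan bond of a benzylated procyanidin B1.
- Forward: catechin and epicatechin are benzylated and joined (4β→8) to the lower dimer. Separately, 2,4,6-trihydroxybenzaldehyde becomes a 2-ethynylphenol whose free oxygen (future O1) takes the ring B carbon C2 as a benzoyloxy acetal and whose alkyne becomes a (Z)-enol benzoate (C3=C4).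
- Key event: acid ionisation gives an O-aryl oxocarbenium ion at C2, C3 attacks it (Prins closure of ring C), and the C4 cation is captured by C8 of the dimer.
- Enabling feature: ring A carries oxygen at C5, C7 and C8a, so C4 is a strongly stabilised benzylic cation site and C3 of the styrene is its nucleophilic carbon; O1 carries the oxocarbenium carbon, and the C3 oxygen sits next to C4 to steer the incoming arene.
- Stereochemistry: the lower units come from the chiral pool; 2,3-cis from the Z alkene and E oxocarbenium in a chair-like closure; 3,4-trans from anti opening of the benzoate-bridged ion; absolute sense of the upper unit from the chiral counteranion.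

Key step: step 10

Assumption: the acid of step 10 is the imidodiphosphorimidate (IDPi) built from two 3,3'-diphenyl-1,1'-binaphthyl-2,2'-diyl units with an NSO2CF3 group on each phosphorus, and the antipode that furnishes the (2R,3R) ring closure is the one used.

Step 1
Reactants: 1 (+)-catechin
Product: 2 5,7,3',4'-tetra-O-benzyl-(+)-catechin
Conditions: BnBr (4.4 equiv), K2CO3, DMF, 0 °C to rt
Reagents that add atoms: benzyl bromide, BrCc1ccccc1
Why: Williamson benzylation of the four phenols with K2CO3, under which the aliphatic 3-OH is not deprotonated; C2 and C3 are untouched.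

Step 2
Reactants: 3 (−)-epicatechin
Product: 4 5,7,3',4'-tetra-O-benzyl-(−)-epicatechin
Conditions: BnBr (4.4 equiv), K2CO3, DMF, 0 °C to rt
Reagents that add atoms: benzyl bromide, BrCc1ccccc1
Why: Williamson benzylation of the phenols only, as in step 1; the 2,3-cis centres are untouched.

Step 3
Reactants: 4 5,7,3',4'-tetra-O-benzyl-(−)-epicatechin
Product: 5 4β-(2-ethoxyethoxy)-5,7,3',4'-tetra-O-benzyl-(−)-epicatechin
Conditions: DDQ (2 equiv), 2-ethoxyethanol (10 equiv), CH2Cl2, rt
Reagents that add atoms: 2-ethoxyethanol, CCOCCO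
Why: DDQ abstracts hydride from the benzylic C4 activated by the ring A ethers and the alcohol adds to the cation trans to the 3-OH (oxidative benzylic etherification), which should give the 4β ether.

Step 4
Reactants: 5 4β-(2-ethoxyethoxy)-5,7,3',4'-tetra-O-benzyl-(−)-epicatechin and 2 5,7,3',4'-tetra-O-benzyl-(+)-catechin
Product: 6 octa-O-benzyl procyanidin B1
Conditions: 2 (4 equiv), Me3SiOSO2CF3 (0.2 equiv), CH2Cl2, −78 °C
Reagents that add atoms: none
Why: The silyl triflate ionises the C4 ether to a ring-A-stabilised flavan-4-yl cation that C8 of 2 attacks anti to the C3 oxygen (Friedel–Crafts-type interflavan coupling), which sets the 3,4-trans (4β→8) centre, while the excess of 2 suppresses oligomers.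

Step 5
Reactants: 7 2,4,6-trihydroxybenzaldehyde
Product: 8 2,4-bis(benzyloxy)-6-hydroxybenzaldehyde
Conditions: BnBr (2.1 equiv), K2CO3, DMF, 0 °C to rt
Reagents that add atoms: benzyl bromide, BrCc1ccccc1
Why: Williamson etherification in which the 4-OH and one ortho OH react while the last ortho OH, hydrogen-bonded to the aldehyde, stays free as the future O1.

Step 6
Reactants: 8 2,4-bis(benzyloxy)-6-hydroxybenzaldehyde
Product: 9 3,5-bis(benzyloxy)-2-ethynylphenol
Conditions: dimethyl (1-diazo-2-oxopropyl)phosphonate (1.5 equiv), K2CO3, MeOH, rt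
Reagents that add atoms: dimethyl (1-diazo-2-oxopropyl)phosphonate, CC(=O)C(=[N+]=[N-])P(=O)(OC)OC
Why: Seyferth–Gilbert homologation with the Ohira–Bestmann reagent turns the aldehyde carbon (future C4) into a terminal alkyne (C4≡C3) under carbonate conditions that benzyl ethers tolerate; no stereocenter is formed.

Step 7
Reactants: 10 4-(benzyloxy)benzaldehyde
Product: 11 bromo[4-(benzyloxy)phenyl]methyl benzoate
Conditions: PhCOBr (1.05 equiv), ZnBr2 (2 mol %), CH2Cl2, 0 °C; used crude
Reagents that add atoms: benzoyl bromide, O=C(Br)c1ccccc1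
Why: Acyl bromides add across aromatic aldehydes under zinc halide catalysis to give α-bromoalkyl esters; the new centre is racemic and is flattened again in step 10.

Step 8
Reactants: 9 3,5-bis(benzyloxy)-2-ethynylphenol and 11 bromo[4-(benzyloxy)phenyl]methyl benzoate
Product: 12 [4-(benzyloxy)phenyl][3,5-bis(benzyloxy)-2-ethynylphenoxy]methyl benzoate
Conditions: iPr2NEt (1.5 equiv), CH2Cl2, −40 to 0 °C
Reagents that add atoms: none
Why: O-alkylation of the phenol by an α-bromoalkyl ester (Williamson type) forms the O1–C2 bond with C2 at the aldehyde oxidation level and a carboxylate leaving group; the acetal carbon is racemic and not retained.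

Step 9
Reactants: 12 [4-(benzyloxy)phenyl][3,5-bis(benzyloxy)-2-ethynylphenoxy]methyl benzoate
Product: 13 (Z)-2-[2,4-bis(benzyloxy)-6-{(benzoyloxy)[4-(benzyloxy)phenyl]methoxy}phenyl]ethenyl benzoate
Conditions: PhCO2H (1.2 equiv), Ru(2-methylallyl)2(Ph2P(CH2)4PPh2) (2 mol %), toluene, 50 °C
Reagents that add atoms: benzoic acid, OC(=O)c1ccccc1
Why: Catalytic anti-Markovnikov hydro-oxycarbonylation of a terminal alkyne through a ruthenium vinylidene, in which benzoate adds to the terminal carbon and protonation of the alkenyl ruthenium should give mainly the (Z)-enol ester; using the same acid as in the acetal ester makes any acyl exchange degenerate.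

Step 10
Reactants: 13 (Z)-2-[2,4-bis(benzyloxy)-6-{(benzoyloxy)[4-(benzyloxy)phenyl]methoxy}phenyl]ethenyl benzoate and 6 octa-O-benzyl procyanidin B1
Product: 16 3-O-benzoyl-5,7,4'-tri-O-benzylepiafzelechin-(4β→8)-octa-O-benzyl procyanidin B1, via oxocarbenium ion 14 (not isolated), via acyloxonium ion 15 (not isolated)
Conditions: 6 (2.5 equiv, excess recovered), IDPi acid C66H41F6N3O8P2S2 (5 mol %, whichever enantiomer leads to the (2R,3R) upper unit of 16), 4 Å MS, CH2Cl2, −60 to −30 °C
Reagents that add atoms: none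
Why: Proposed new method: the chiral acid ionises the benzoyloxy acetal of 13 (benzoic acid leaves) to the (E)-O-aryl oxocarbenium ion 14, C3 of the (Z)-enol benzoate attacks C2 in a Prins closure, the resulting C4 benzylic cation is held by the neighbouring benzoate as acyloxonium ion 15, and C8 of the upper ring A of 6 opens it at C4 in a Friedel–Crafts step that returns the proton; the closest known reaction types are the Lewis acid Prins cyclisation of α-acyloxy ethers ended by Friedel–Crafts arylation and the asymmetric Prins cyclisation under confined chiral Brønsted acids, neither yet shown for an O-aryl oxocarbenium ion and a β-acyloxystyrene closing a flavan ring. Ring C closes at C2–C3 in a 6-endo-trig mode with respect to the C3=C4 styrene bond through a chair-like transition state. C2 and C3 are set together: the (E)-oxocarbenium places the ring B aryl equatorial and the (Z)-alkene places the benzoate axial, which gives the 2,3-cis relation, while the chiral counteranion paired with 14 decides which alkene face is attacked and so the (2R,3R) sense. C4 is set by anti opening of the cis-fused acyloxonium ring, which gives the 3,4-trans (4β) aryl group. The step needs attack through C3 and not C4 (6-endo, not 5-exo), which the 5,7-dibenzyloxy ring A should secure by stabilising positive charge at C4 while the benzoate is only a weak donor, and it needs C8 rather than C6 of the upper unit of 6 to react, which is the usual site for benzylated flavan-3-ol nucleophiles.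

Step 11
Reactants: 16 3-O-benzoyl-5,7,4'-tri-O-benzylepiafzelechin-(4β→8)-octa-O-benzyl procyanidin B1
Product: 17 5,7,4'-tri-O-benzylepiafzelechin-(4β→8)-octa-O-benzyl procyanidin B1
Conditions: NaOMe (0.3 equiv), MeOH/THF, 40 °C
Reagents that add atoms: none
Why: Base-catalysed transesterification (Zemplén type) removes the axial benzoate without touching benzyl ethers, interflavan bonds or stereocenters.

Step 12
Reactants: 17 5,7,4'-tri-O-benzylepiafzelechin-(4β→8)-octa-O-benzyl procyanidin B1
Product: 18 (−)-epiafzelechin-(4β→8)-(−)-epicatechin-(4β→8)-(+)-catechin (CNP0158921.1)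
Conditions: H2 (1 atm), Pd(OH)2/C, THF/MeOH/H2O, rt
Reagents that add atoms: none
Why: Hydrogenolysis of the eleven benzyl ethers under neutral conditions leaves the acid-labile interflavan bonds and all nine stereocenters intact.

**Compound list**
1 | (+)-catechin, (2R,3S)-2-(3,4-dihydroxyphenyl)chromane-3,5,7-triol | Oc1cc(O)c2c(c1)O[C@H](c1ccc(O)c(O)c1)[C@@H](O)C2 | starting material
2 | 5,7,3',4'-tetra-O-benzyl-(+)-catechin (3-OH free) | c1ccccc1COc1cc(OCc2ccccc2)c2c(c1)O[C@H](c1ccc(OCc3ccccc3)c(OCc3ccccc3)c1)[C@@H](O)C2 | intermediate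
3 | (−)-epicatechin, (2R,3R)-2-(3,4-dihydroxyphenyl)chromane-3,5,7-triol | Oc1cc(O)c2c(c1)O[C@H](c1ccc(O)c(O)c1)[C@H](O)C2 | starting material
4 | 5,7,3',4'-tetra-O-benzyl-(−)-epicatechin (3-OH free) | c1ccccc1COc1cc(OCc2ccccc2)c2c(c1)O[C@H](c1ccc(OCc3ccccc3)c(OCc3ccccc3)c1)[C@H](O)C2 | intermediate
5 | 4β-(2-ethoxyethoxy)-5,7,3',4'-tetra-O-benzyl-(−)-epicatechin (2,3-cis, 3,4-trans, 3-OH free) | c1ccccc1COc1cc(OCc2ccccc2)c2c(c1)O[C@H](c1ccc(OCc3ccccc3)c(OCc3ccccc3)c1)[C@H](O)[C@H]2OCCOCC | intermediate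
6 | octa-O-benzyl procyanidin B1: 5,7,3',4'-tetra-O-benzylepicatechin-(4β→8)-5,7,3',4'-tetra-O-benzylcatechin, both 3-OH free | c1ccccc1COc1cc(OCc2ccccc2)c2c(c1)O[C@H](c1ccc(OCc3ccccc3)c(OCc3ccccc3)c1)[C@H](O)[C@H]2c1c(OCc2ccccc2)cc(OCc2ccccc2)c2c1O[C@H](c1ccc(OCc3ccccc3)c(OCc3ccccc3)c1)[C@@H](O)C2 | intermediate
7 | 2,4,6-trihydroxybenzaldehyde | O=Cc1c(O)cc(O)cc1O | starting material
8 | 2,4-bis(benzyloxy)-6-hydroxybenzaldehyde | O=Cc1c(O)cc(OCc2ccccc2)cc1OCc1ccccc1 | intermediate
9 | 3,5-bis(benzyloxy)-2-ethynylphenol | C#Cc1c(O)cc(OCc2ccccc2)cc1OCc1ccccc1 | intermediate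
10 | 4-(benzyloxy)benzaldehyde | O=Cc1ccc(OCc2ccccc2)cc1 | starting material
11 | bromo[4-(benzyloxy)phenyl]methyl benzoate (racemic) | O=C(OC(Br)c1ccc(OCc2ccccc2)cc1)c1ccccc1 | intermediate
12 | [4-(benzyloxy)phenyl][3,5-bis(benzyloxy)-2-ethynylphenoxy]methyl benzoate (racemic at the acetal carbon) | C#Cc1c(OC(OC(=O)c2ccccc2)c2ccc(OCc3ccccc3)cc2)cc(OCc2ccccc2)cc1OCc1ccccc1 | intermediate
13 | (Z)-2-[2,4-bis(benzyloxy)-6-{(benzoyloxy)[4-(benzyloxy)phenyl]methoxy}phenyl]ethenyl benzoate (racemic at the acetal carbon) | O=C(O/C=C\c1c(OC(OC(=O)c2ccccc2)c2ccc(OCc3ccccc3)cc2)cc(OCc2ccccc2)cc1OCc1ccccc1)c1ccccc1 | intermediate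
14 | (E)-O-aryl oxocarbenium ion from 13: {2-[(Z)-2-(benzoyloxy)ethenyl]-3,5-bis(benzyloxy)phenyl}[4-(benzyloxy)benzylidene]oxonium | O=C(O/C=C\c1c(/[O+]=C/c2ccc(OCc3ccccc3)cc2)cc(OCc2ccccc2)cc1OCc1ccccc1)c1ccccc1 | intermediate
15 | acyloxonium ion: (2R,3S)-5,7-bis(benzyloxy)-2-[4-(benzyloxy)phenyl]flavan with a 2-phenyl-1,3-dioxolan-2-ylium ring cis-fused across C3–C4, both oxygens cis to the C2 aryl | c1ccccc1COc1ccc([C@H]2Oc3cc(OCc4ccccc4)cc(OCc4ccccc4)c3[C@H]3[O+]=C(c4ccccc4)O[C@@H]23)cc1 | intermediate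
16 | 3-O-benzoyl-5,7,4'-tri-O-benzylepiafzelechin-(4β→8)-5,7,3',4'-tetra-O-benzylepicatechin-(4β→8)-5,7,3',4'-tetra-O-benzylcatechin | c1ccccc1COc1ccc([C@H]2Oc3cc(OCc4ccccc4)cc(OCc4ccccc4)c3[C@H](c3c(OCc4ccccc4)cc(OCc4ccccc4)c4c3O[C@H](c3ccc(OCc5ccccc5)c(OCc5ccccc5)c3)[C@H](O)[C@H]4c3c(OCc4ccccc4)cc(OCc4ccccc4)c4c3O[C@H](c3ccc(OCc5ccccc5)c(OCc5ccccc5)c3)[C@@H](O)C4)[C@H]2OC(=O)c2ccccc2)cc1 | intermediate
17 | 5,7,4'-tri-O-benzylepiafzelechin-(4β→8)-5,7,3',4'-tetra-O-benzylepicatechin-(4β→8)-5,7,3',4'-tetra-O-benzylcatechin (three 3-OH free) | c1ccccc1COc1ccc([C@H]2Oc3cc(OCc4ccccc4)cc(OCc4ccccc4)c3[C@H](c3c(OCc4ccccc4)cc(OCc4ccccc4)c4c3O[C@H](c3ccc(OCc5ccccc5)c(OCc5ccccc5)c3)[C@H](O)[C@H]4c3c(OCc4ccccc4)cc(OCc4ccccc4)c4c3O[C@H](c3ccc(OCc5ccccc5)c(OCc5ccccc5)c3)[C@@H](O)C4)[C@H]2O)cc1 | intermediate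
18 | (−)-epiafzelechin-(4β→8)-(−)-epicatechin-(4β→8)-(+)-catechin, CNP0158921.1 | Oc1ccc([C@H]2Oc3cc(O)cc(O)c3[C@H](c3c(O)cc(O)c4c3O[C@H](c3ccc(O)c(O)c3)[C@H](O)[C@H]4c3c(O)cc(O)c4c3O[C@H](c3ccc(O)c(O)c3)[C@@H](O)C4)[C@H]2O)cc1 | target

Total step count: 12. Longest linear sequence: 7 steps (steps 5, 6, 8, 9, 10, 11, 12, from 7 to 18).

**Steps most likely to fail**

Step 10. The chiral acid may give poor facial selectivity in the Prins closure, so that the trimer with the mirror-image upper unit is formed alongside. The enol benzoate may also be protonated instead of the acetal being ionised, or ion 14 may be captured by 6 before the ring closes. The fallback uses known chemistry and gives up the C2–C3 closure. Commercial (−)-epiafzelechin F1 is benzylated (BnBr, K2CO3, DMF) to 5,7,4'-tri-O-benzyl-(−)-epiafzelechin F2. F2 is oxidised at C4 with DDQ in the presence of 2-ethoxyethanol to 4β-(2-ethoxyethoxy)-5,7,4'-tri-O-benzyl-(−)-epiafzelechin F3. F3 is then coupled with an excess of 6 (Me3SiOSO2CF3, CH2Cl2, −78 °C, as in step 4). The fallback sets out from 6 and comes back to the route at 17.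

Step 9. The acid-labile benzoyloxy acetal may be lost under warm carboxylic acid and ruthenium, either by early ionisation with unselective ring closure or by attack of O1 on the ruthenium vinylidene with expulsion of the acetal carbon; the Z geometry may also erode. The fallback changes the order so that the acetal is made last. 9 is silylated (iPr3SiCl, imidazole, DMF) to [3,5-bis(benzyloxy)-2-ethynylphenoxy]triisopropylsilane F4. F4 takes up benzoic acid under the same ruthenium catalyst to give (Z)-2-{2,4-bis(benzyloxy)-6-[(triisopropylsilyl)oxy]phenyl}ethenyl benzoate F5. The silyl group is removed with Bu4NF buffered with acetic acid at 0 °C to give (Z)-2-[2,4-bis(benzyloxy)-6-hydroxyphenyl]ethenyl benzoate F6. F6 is O-alkylated with 11 (iPr2NEt, CH2Cl2, −40 °C). The fallback sets out from 9 and comes back at 13.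

Step 8. The electron-rich ring of 9 may be alkylated at carbon, or the benzoyl group may be transferred to the phenoxide, instead of O-alkylation. The fallback builds the acetal by reductive acylation. 9 is esterified with 4-(benzyloxy)benzoyl chloride (Et3N, DMAP, CH2Cl2) to 3,5-bis(benzyloxy)-2-ethynylphenyl 4-(benzyloxy)benzoate F7. F7 is reduced with iBu2AlH in CH2Cl2 at −78 °C and trapped in the same flask with benzoic anhydride, pyridine and DMAP. The fallback sets out from 9 and comes back at 12.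

**Further compounds**
F1 | step 10 | (−)-epiafzelechin, (2R,3R)-2-(4-hydroxyphenyl)chromane-3,5,7-triol | Oc1ccc([C@H]2Oc3cc(O)cc(O)c3C[C@H]2O)cc1
F2 | step 10 | 5,7,4'-tri-O-benzyl-(−)-epiafzelechin | c1ccccc1COc1ccc([C@H]2Oc3cc(OCc4ccccc4)cc(OCc4ccccc4)c3C[C@H]2O)cc1
F3 | step 10 | 4β-(2-ethoxyethoxy)-5,7,4'-tri-O-benzyl-(−)-epiafzelechin | c1ccccc1COc1ccc([C@H]2Oc3cc(OCc4ccccc4)cc(OCc4ccccc4)c3[C@H](OCCOCC)[C@H]2O)cc1
F4 | step 9 | [3,5-bis(benzyloxy)-2-ethynylphenoxy]triisopropylsilane | C#Cc1c(O[Si](C(C)C)(C(C)C)C(C)C)cc(OCc2ccccc2)cc1OCc1ccccc1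
F5 | step 9 | (Z)-2-{2,4-bis(benzyloxy)-6-[(triisopropylsilyl)oxy]phenyl}ethenyl benzoate | O=C(O/C=C\c1c(O[Si](C(C)C)(C(C)C)C(C)C)cc(OCc2ccccc2)cc1OCc1ccccc1)c1ccccc1
F6 | step 9 | (Z)-2-[2,4-bis(benzyloxy)-6-hydroxyphenyl]ethenyl benzoate | O=C(O/C=C\c1c(O)cc(OCc2ccccc2)cc1OCc1ccccc1)c1ccccc1
F7 | step 8 | 3,5-bis(benzyloxy)-2-ethynylphenyl 4-(benzyloxy)benzoate | C#Cc1c(OC(=O)c2ccc(OCc3ccccc3)cc2)cc(OCc2ccccc2)cc1OCc1ccccc1
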